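**Retrosynthetic overview**
- Feature: the bond between the exocyclic ketone carbon (C7, on lactone C3) and C1 of ring A (4-hydroxy-3-methoxyphenyl). It joins a β-keto lactone with an acidic C3–H, open to retro-Claisen cleavage, to a ring with a free C4 phenol, so it is made last, without base and without a phenol protecting group.
- Disconnection 1 (key): C7–C1(ring A) → S-ethyl thioester 13 + arylboronic acid 14 (Liebeskind–Srogl acyl coupling).
- Disconnection 2: C7–S, then C3–C7 → acid 11 → (R)-lactone 9 + CO2 (enolate carboxylation, then thioesterification).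
- Disconnection 3: lactone O1–C2 and C3–C4 → imide 4 + tert-butyl bromoacetate 5 (auxiliary-controlled alkylation sets C4; reduction and lactonisation close the ring).
- Ring order: rings A and B (3,4-dimethoxyphenyl) are bought; the butyrolactone is the only ring formed (step 3); C3 settles trans to the C4 benzyl group by equilibration.

Key step: step 6

Remark: C3 of the 3-acyl lactones 11, 13 and 15 carries an acidic hydrogen and epimerises readily, so these compounds are written as the thermodynamically preferred 3,4-trans isomers; boronic acid 14 is taken as purchasable.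

**Route**

Step 1
Reactants: 1 3-(3,4-dimethoxyphenyl)propanoic acid; 2 (4S)-4-benzyl-1,3-oxazolidin-2-one
Product: 4 (4S)-4-benzyl-3-[3-(3,4-dimethoxyphenyl)propanoyl]-1,3-oxazolidin-2-one, via mixed pivalic anhydride 3 (not isolated)
Conditions: t-BuCOCl, Et3N, THF, −20 °C; then 2, LiCl, −20 °C → rt
Reagents that add atoms: none
Why: Mixed-anhydride N-acylation of an Evans oxazolidinone, in which the oxazolidinone activated by LiCl and Et3N attacks the unhindered arylpropanoyl carbonyl of 3 rather than the pivaloyl carbonyl; no stereocentre is formed or touched.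

Step 2
Reactants: 4 (4S)-4-benzyl-3-[3-(3,4-dimethoxyphenyl)propanoyl]-1,3-oxazolidin-2-one; 5 tert-butyl bromoacetate
Product: 7 tert-butyl (3R)-3-{[(4S)-4-benzyl-2-oxo-1,3-oxazolidin-3-yl]carbonyl}-4-(3,4-dimethoxyphenyl)butanoate, via sodium Z-enolate 6 (not isolated)
Conditions: NaN(SiMe3)2, THF, −78 °C; then 5, −78 → −40 °C
Reagents that add atoms: none
Why: Evans asymmetric alkylation, in which the C4 benzyl group of the auxiliary shields one face of the chelated Z-enolate 6 so that the α-bromo ester adds from the other face and sets the future lactone C4 as R; the minor diastereomer should be removable by chromatography or crystallisation.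

Step 3
Reactants: 7 tert-butyl (3R)-3-{[(4S)-4-benzyl-2-oxo-1,3-oxazolidin-3-yl]carbonyl}-4-(3,4-dimethoxyphenyl)butanoate
Product: 9 (4R)-4-(3,4-dimethoxybenzyl)dihydrofuran-2(3H)-one, via hydroxy ester 8 (not isolated)
Conditions: LiBH4, MeOH (1 equiv), THF, 0 °C; aq. NH4Cl work-up; then p-TsOH·H2O (cat.), toluene, 80 °C
Reagents that add atoms: none
Why: Reductive removal of the auxiliary with LiBH4 (the imide carbonyl is far more electrophilic than the hindered tert-butyl ester) followed by acid-catalysed lactonisation of the γ-hydroxy tert-butyl ester (intramolecular transesterification) should close the butyrolactone; the stereocentre is β to the carbonyl and cannot epimerise.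

Step 4
Reactants: 9 (4R)-4-(3,4-dimethoxybenzyl)dihydrofuran-2(3H)-one
Product: 11 (3S,4R)-4-(3,4-dimethoxybenzyl)-2-oxotetrahydrofuran-3-carboxylic acid, via lithium enolate 10 (not isolated)
Conditions: LiN(iPr)2, THF, −78 °C; CO2 (dry gas), −78 → 0 °C; then 1 M HCl, 0 °C; concentrate below 30 °C
Reagents that add atoms: carbon dioxide, O=C=O
Why: Carboxylation of a lactone lithium enolate with CO2, which should add anti to the C4 benzyl group; as C3 of the product is enolisable, the 3,4-trans acid is also the thermodynamic isomer.

Step 5
Reactants: 11 (3S,4R)-4-(3,4-dimethoxybenzyl)-2-oxotetrahydrofuran-3-carboxylic acid; 12 ethanethiol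
Product: 13 S-ethyl (3R,4R)-4-(3,4-dimethoxybenzyl)-2-oxotetrahydrofuran-3-carbothioate
Conditions: DCC, DMAP (5 mol %), CH2Cl2, 0 °C → rt
Reagents that add atoms: none
Why: Steglich-type thioesterification, in which the carbodiimide-activated malonic half-acid should be captured by the soft, strongly nucleophilic thiol at 0 °C faster than it decarboxylates, with the lactone untouched and C3 remaining trans (the descriptor changes to 3R only because sulfur raises the priority of the exocyclic carbonyl).

Step 6
Reactants: 13 S-ethyl (3R,4R)-4-(3,4-dimethoxybenzyl)-2-oxotetrahydrofuran-3-carbothioate; 14 (4-hydroxy-3-methoxyphenyl)boronic acid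
Product: 15 (3S,4R)-4-(3,4-dimethoxybenzyl)-3-(4-hydroxy-3-methoxybenzoyl)dihydrofuran-2(3H)-one
Conditions: 14 (1.5–2 equiv), Pd2(dba)3 (2.5 mol %), tri(2-furyl)phosphine (10 mol %), Cu(O2C-2-thienyl) (monovalent copper thiophene-2-carboxylate, CuTC, 1.6 equiv), degassed THF, 50 °C, Ar; aq. NH4Cl/EDTA work-up
Reagents that add atoms: none
Why: Zerovalent palladium carrying tri(2-furyl)phosphine should insert into the acyl C–S bond of 13 while the thiophilic monovalent copper carboxylate binds sulfur and its carboxylate activates boron, so the aryl group of 14 is transferred to the acylpalladium and reductive elimination releases the aryl ketone, copper leaving as its ethanethiolate. The closest known reaction is the Liebeskind–Srogl thioester–boronic acid ketone synthesis, which is established for thioesters with epimerisable α-centres and tolerates protic groups. No ring closes and no stereocentre is created: C4 is remote from the reacting carbon, and C3, now flanked by the ketone and the lactone carbonyl, equilibrates through its enol to the 3,4-trans (3S,4R) isomer under control of the C4 benzyl group. The step needs insertion into C–S and not into the lactone C–O bond, arylation at carbon and not acylation or arylation of the phenol oxygen, and survival of the β-keto lactone; these rest on copper-assisted C–S activation that an ester cannot undergo, on the absence of base and oxygen (no phenoxide, no oxidative copper arylation), and on a neutral medium with no alkoxide or hydroxide to start a retro-Claisen cleavage.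

**Compound list**

1 | 3-(3,4-dimethoxyphenyl)propanoic acid | COc1ccc(CCC(=O)O)cc1OC | starting material
2 | (4S)-4-benzyl-1,3-oxazolidin-2-one | O=C1N[C@@H](Cc2ccccc2)CO1 | starting material
3 | 3-(3,4-dimethoxyphenyl)propanoic pivalic anhydride (formed in the flask) | COc1ccc(CCC(=O)OC(=O)C(C)(C)C)cc1OC | intermediate
4 | (4S)-4-benzyl-3-[3-(3,4-dimethoxyphenyl)propanoyl]-1,3-oxazolidin-2-one | COc1ccc(CCC(=O)N2[C@@H](Cc3ccccc3)COC2=O)cc1OC | intermediate
5 | tert-butyl bromoacetate | CC(C)(C)OC(=O)CBr | starting material
6 | sodium (Z)-enolate of 4 (formed in the flask) | COc1ccc(C/C=C(\[O-])N2[C@@H](Cc3ccccc3)COC2=O)cc1OC.[Na+] | intermediate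
7 | tert-butyl (3R)-3-{[(4S)-4-benzyl-2-oxo-1,3-oxazolidin-3-yl]carbonyl}-4-(3,4-dimethoxyphenyl)butanoate | CC(C)(C)OC(=O)C[C@@H](Cc1ccc(OC)c(OC)c1)C(=O)N1[C@@H](Cc2ccccc2)COC1=O | intermediate
8 | tert-butyl (3R)-4-(3,4-dimethoxyphenyl)-3-(hydroxymethyl)butanoate (carried on crude) | CC(C)(C)OC(=O)C[C@@H](Cc1ccc(OC)c(OC)c1)CO | intermediate
9 | (4R)-4-(3,4-dimethoxybenzyl)dihydrofuran-2(3H)-one | O=C1C[C@@H](Cc2ccc(OC)c(OC)c2)CO1 | intermediate
10 | lithium enolate of 9 (formed in the flask) | [Li+].[O-]C1=C[C@@H](Cc2ccc(OC)c(OC)c2)CO1 | intermediate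
11 | (3S,4R)-4-(3,4-dimethoxybenzyl)-2-oxotetrahydrofuran-3-carboxylic acid | OC(=O)[C@H]1C(=O)OC[C@@H]1Cc1ccc(OC)c(OC)c1 | intermediate
12 | ethanethiol | CCS | starting material
13 | S-ethyl (3R,4R)-4-(3,4-dimethoxybenzyl)-2-oxotetrahydrofuran-3-carbothioate | CCSC(=O)[C@H]1C(=O)OC[C@@H]1Cc1ccc(OC)c(OC)c1 | intermediate
14 | (4-hydroxy-3-methoxyphenyl)boronic acid | COc1cc(B(O)O)ccc1O | starting material
15 | (3S,4R)-4-(3,4-dimethoxybenzyl)-3-(4-hydroxy-3-methoxybenzoyl)dihydrofuran-2(3H)-one | COc1cc(C(=O)[C@H]2C(=O)OC[C@@H]2Cc2ccc(OC)c(OC)c2)ccc1O | target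

**Step count and risks**

Total step count: 6. Longest linear sequence: 6 steps (1 → 4 → 7 → 9 → 11 → 13 → 15).

Steps most likely to fail:

Step 6. The thiophilic copper salt may turn the malonyl-type thioester into an acylating agent for the free phenol (acyl transfer to oxygen instead of carbon). The electron-rich boronic acid may also lose boron by protonation, and the enolisable β-keto lactone may bind copper or palladium and stall the cycle. The fallback sets out from lactone 9 and comes back at 15. The lithium enolate of 9 (LiN(SiMe3)2, THF, −78 °C) would be added to 4-(benzyloxy)-3-methoxybenzaldehyde, anti to the C4 benzyl group, to give the aldol adduct (3S,4R)-3-{[4-(benzyloxy)-3-methoxyphenyl](hydroxy)methyl}-4-(3,4-dimethoxybenzyl)dihydrofuran-2(3H)-one F1 as a mixture of carbinol epimers. Dess–Martin oxidation (NaHCO3, CH2Cl2) would give the benzyl ether (3S,4R)-3-[4-(benzyloxy)-3-methoxybenzoyl]-4-(3,4-dimethoxybenzyl)dihydrofuran-2(3H)-one F2. Hydrogenolysis (H2, palladium on carbon, EtOAc) would then free the phenol to give 15.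

Step 5. The activated malonic half-acid may decarboxylate, or the O-acylisourea may rearrange to an N-acylurea, before the thiol captures it. The fallback sets out from lactone 9 and comes back at 13, bypassing the free acid. The enolate of 9 (LiN(SiMe3)2, 2.1 equiv, THF, −78 °C) would be C-acylated with S-ethyl carbonochloridothioate (CCSC(=O)Cl), the second equivalent of base taking up the acidic C3–H of the product. This should give 13 directly after a mildly acidic quench; no compound outside the list is made (F0).

Step 4. The enolate may be captured incompletely by CO2, the lactone enolate may undergo Claisen self-condensation, or the free acid may lose CO2 during isolation. The fallback sets out from lactone 9 and comes back at 11. The enolate of 9 (LiN(SiMe3)2, 2.1 equiv, THF, −78 °C) would be acylated with di-tert-butyl dicarbonate to the neutral, chromatographable ester tert-butyl (3R,4R)-4-(3,4-dimethoxybenzyl)-2-oxotetrahydrofuran-3-carboxylate F3. Cleavage with CF3CO2H in CH2Cl2 at 0 °C would then give acid 11 without heating.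

Further compounds
F1 | step 6 | (3S,4R)-3-{[4-(benzyloxy)-3-methoxyphenyl](hydroxy)methyl}-4-(3,4-dimethoxybenzyl)dihydrofuran-2(3H)-one (carbinol epimers) | COc1cc(C(O)[C@H]2C(=O)OC[C@@H]2Cc2ccc(OC)c(OC)c2)ccc1OCc1ccccc1
F2 | step 6 | (3S,4R)-3-[4-(benzyloxy)-3-methoxybenzoyl]-4-(3,4-dimethoxybenzyl)dihydrofuran-2(3H)-one | COc1cc(C(=O)[C@H]2C(=O)OC[C@@H]2Cc2ccc(OC)c(OC)c2)ccc1OCc1ccccc1
F0 | step 5 | none | none
F3 | step 4 | tert-butyl (3R,4R)-4-(3,4-dimethoxybenzyl)-2-oxotetrahydrofuran-3-carboxylate | CC(C)(C)OC(=O)[C@H]1C(=O)OC[C@@H]1Cc1ccc(OC)c(OC)c1
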